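**Retrosynthetic overview**

1. The pyranone is attached last: C3 of purchased 4-hydroxy-6-methyl-2-pyranone is joined to the allylic end of the chain by Tsuji–Trost allylation, so the cyclohexane is the only ring that is built.
2. The chain is joined to the ring by B-alkyl Suzuki coupling of a geraniol-derived homoallylborane with a cyclohexenyl triflate; the ring methine stereocentre and the exocyclic methylene then arise together by reductive 1,3-transposition of the (cyclohexenyl)methanol.
3. The carbinol configuration comes from a CBS reduction of the 2,2-dimethyl ketone.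
4. The cyclohexane is made in one step from methyl 4-methyl-3-oxopentanoate and acrolein by a domino Michael/aldol [3+3] annulation, which forms the bond from the methylene-bearing ring carbon to its ring CH2 neighbour and the bond from CMe2 to the carbinol carbon.
5. Enabling feature: in the cyclohexane the unbranched arc CH2–CH2–CH(OH) is acrolein, and the opposite arc C(=CH2)–CH(chain)–CMe2 is the α-carbon, ketone carbon and γ-carbon of a β-keto ester whose ester carbon is the exocyclic methylene carbon. The hydroxyl sits next to the quaternary CMe2 carbon, exactly where an aldol of an isopropyl ketone onto an aldehyde places it.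

Key step: step 1

Remark on the chemistry: compounds 4, 5 and 6 are keto/enol and epimer mixtures at the ester-bearing ring carbon; this is assumed to be of no consequence because that carbon becomes sp2 in step 3.

**Route**

Step 1
Reactants: 1 methyl 4-methyl-3-oxopentanoate; 2 acrolein
Product: 4 methyl 4-hydroxy-3,3-dimethyl-2-oxocyclohexane-1-carboxylate (racemic), via Michael adduct 3 (not isolated)
Conditions: 1 in excess, acrolein added slowly, 1,1,3,3-tetramethylguanidine (20 mol %), MeCN, −20 °C → 40 °C
Reagents that add atoms: none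
Why: Base-catalysed domino Michael/aldol [3+3] annulation: the enolate of β-keto ester 1 adds through its doubly activated α-carbon to the β-carbon of acrolein (first new ring bond), and in keto aldehyde 3 the enolate on the isopropyl side of the ketone then adds to the formyl carbon (second new ring bond, creating the quaternary CMe2 carbon next to the carbinol). The closest known reaction types are the tandem Michael–aldol annulation of β-keto esters with acrolein or methacrolein that is used to make bicyclo[3.3.1]nonanone ketols, and the Robinson annulation. The cyclohexane, the only ring closed, forms in a 6-(enolendo)-exo-trig aldol closure. The carbinol centre arises without control (racemate) and is reset by reagent control in steps 2 and 4, and the ester-bearing carbon is epimerisable and becomes sp2 in step 3, so no stereoselectivity is asked of this step. It does need site selectivity, which the substrate provides: only the α-carbon is acidic enough for the conjugate addition, aldol closure through that carbon or through the aldehyde α-carbon would make four-membered rings and O-closure to the lactol is reversible, so the six-membered C–C closure through the tertiary carbon is the productive outlet, and the quaternary carbon rules out dehydration so the hydroxyl survives. Slow addition of acrolein to an excess of 1 is meant to hold back a second conjugate addition.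

Step 2
Reactants: 4 methyl 4-hydroxy-3,3-dimethyl-2-oxocyclohexane-1-carboxylate
Product: 5 methyl 3,3-dimethyl-2,4-dioxocyclohexane-1-carboxylate
Conditions: Dess–Martin periodinane, CH2Cl2, 0 °C → 25 °C
Reagents that add atoms: none
Why: Dess–Martin oxidation of the hindered secondary alcohol gives the 2,2-dimethyl-1,3-dione, which erases the uncontrolled carbinol centre so that it can be reset enantioselectively in step 4; the non-enolisable dione is kept away from nucleophilic base to avoid retro-Claisen cleavage.

Step 3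
Reactants: 5 methyl 3,3-dimethyl-2,4-dioxocyclohexane-1-carboxylate
Product: 7 methyl 3,3-dimethyl-4-oxo-2-(trifluoromethanesulfonyloxy)cyclohex-1-ene-1-carboxylate, via sodium enolate 6 (not isolated)
Conditions: NaH (1.05 equiv), THF, 0 °C; then PhNTf2, 0 °C → 25 °C
Reagents that add atoms: N-phenylbis(trifluoromethanesulfonimide), O=S(=O)(N(c1ccccc1)S(=O)(=O)C(F)(F)F)C(F)(F)F
Why: Regioselective enol triflate formation, in which NaH deprotonates only the β-keto ester (the most acidic site) and O-sulfonylation of the chelated enolate places the triflate on the former ketone carbon while the other ketone stays untouched.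

Step 4
Reactants: 7 methyl 3,3-dimethyl-4-oxo-2-(trifluoromethanesulfonyloxy)cyclohex-1-ene-1-carboxylate
Product: 8 methyl (4S)-4-hydroxy-3,3-dimethyl-2-(trifluoromethanesulfonyloxy)cyclohex-1-ene-1-carboxylate
Conditions: (R)-2-methyl-CBS-oxazaborolidine (10 mol %), BH3·SMe2, THF, −20 °C; MeOH quench
Reagents that add atoms: none
Why: Corey–Bakshi–Shibata reduction, in which the (R)-oxazaborolidine binds the ketone on the side of the ring CH2 (small group), away from the quaternary CMe2 carbon (large group), and delivers hydride from the coordinated borane to one face, so the (S)-carbinol centre is set by reagent control.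

Step 5
Reactants: 8 methyl (4S)-4-hydroxy-3,3-dimethyl-2-(trifluoromethanesulfonyloxy)cyclohex-1-ene-1-carboxylate
Product: 9 methyl (4S)-4-[(tert-butyldimethylsilyl)oxy]-3,3-dimethyl-2-(trifluoromethanesulfonyloxy)cyclohex-1-ene-1-carboxylate
Conditions: TBSOTf, 2,6-lutidine, CH2Cl2, −78 °C → 0 °C
Reagents that add atoms: tert-butyldimethylsilyl trifluoromethanesulfonate, CC(C)(C)[Si](C)(C)OS(=O)(=O)C(F)(F)F
Why: Silylation of the hindered secondary alcohol with the reactive silyl triflate; the bulky silyl ether, which cannot donate a hydrogen bond, is wanted for the facial control in step 12.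

Step 6
Reactants: 10 geraniol
Product: 11 tert-butyl{[(2E)-3,7-dimethylocta-2,6-dien-1-yl]oxy}dimethylsilane
Conditions: TBSCl, imidazole, CH2Cl2, 25 °C
Reagents that add atoms: tert-butyldimethylsilyl chloride, CC(C)(C)[Si](C)(C)Cl
Why: Standard silylation of the primary allylic alcohol, which carries the chain terminus through the oxidation and organometallic steps.

Step 7
Reactants: 11 tert-butyl{[(2E)-3,7-dimethylocta-2,6-dien-1-yl]oxy}dimethylsilane
Product: 12 (2E,6E)-8-[(tert-butyldimethylsilyl)oxy]-2,6-dimethylocta-2,6-dien-1-ol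
Conditions: SeO2 (10 mol %), t-BuOOH, salicylic acid (10 mol %), CH2Cl2, 0 °C → 25 °C
Reagents that add atoms: tert-butyl hydroperoxide, CC(C)(C)OO (oxygen delivered through the SeO2 catalyst, O=[Se]=O)
Why: SeO2/t-BuOOH allylic oxidation (ene reaction followed by [2,3]-sigmatropic shift), which is selective for the (E)-methyl group of the terminal trisubstituted alkene and leaves the alkene geometry intact.

Step 8
Reactants: 12 (2E,6E)-8-[(tert-butyldimethylsilyl)oxy]-2,6-dimethylocta-2,6-dien-1-ol
Product: 13 (2E,6E)-8-[(tert-butyldimethylsilyl)oxy]-2,6-dimethylocta-2,6-dienal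
Conditions: Dess–Martin periodinane, CH2Cl2, 0 °C → 25 °C
Reagents that add atoms: none
Why: Dess–Martin oxidation of the primary allylic alcohol to the enal under neutral conditions, without E/Z isomerisation.

Step 9
Reactants: 13 (2E,6E)-8-[(tert-butyldimethylsilyl)oxy]-2,6-dimethylocta-2,6-dienal
Product: 14 tert-butyl{[(2E,6E)-3,7-dimethylnona-2,6,8-trien-1-yl]oxy}dimethylsilane
Conditions: Ph3PCH3Br, KOtBu, THF, 0 °C
Reagents that add atoms: methyltriphenylphosphonium bromide, C[P+](c1ccccc1)(c1ccccc1)c1ccccc1.[Br-]
Why: Wittig methylenation of the enal with the non-stabilised ylide gives the terminal 1,3-diene; no stereocentre or new alkene geometry is created.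

Step 10
Reactants: 14 tert-butyl{[(2E,6E)-3,7-dimethylnona-2,6,8-trien-1-yl]oxy}dimethylsilane; 9 methyl (4S)-4-[(tert-butyldimethylsilyl)oxy]-3,3-dimethyl-2-(trifluoromethanesulfonyloxy)cyclohex-1-ene-1-carboxylate
Product: 16 methyl (4S)-4-[(tert-butyldimethylsilyl)oxy]-2-[(3E,7E)-9-[(tert-butyldimethylsilyl)oxy]-3,7-dimethylnona-3,7-dien-1-yl]-3,3-dimethylcyclohex-1-ene-1-carboxylate, via alkylborane 15 (not isolated)
Conditions: 9-BBN, THF, 0 °C → 25 °C; then 9, PdCl2(dppf) (5 mol %), aqueous K3PO4, DMF, 50 °C
Reagents that add atoms: none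
Why: One-pot hydroboration/B-alkyl Suzuki–Miyaura coupling, in which 9-BBN adds to the monosubstituted terminus of the diene much faster than to the trisubstituted alkenes and the primary alkylborane couples with the electron-poor vinyl triflate without moving the ring double bond.

Step 11
Reactants: 16 methyl (4S)-4-[(tert-butyldimethylsilyl)oxy]-2-[(3E,7E)-9-[(tert-butyldimethylsilyl)oxy]-3,7-dimethylnona-3,7-dien-1-yl]-3,3-dimethylcyclohex-1-ene-1-carboxylate
Product: 17 {(4S)-4-[(tert-butyldimethylsilyl)oxy]-2-[(3E,7E)-9-[(tert-butyldimethylsilyl)oxy]-3,7-dimethylnona-3,7-dien-1-yl]-3,3-dimethylcyclohex-1-en-1-yl}methanol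
Conditions: DIBAL-H (3 equiv), CH2Cl2, −78 °C → 0 °C; Rochelle salt work-up
Reagents that add atoms: none
Why: DIBAL-H 1,2-reduction of the conjugated ester to the primary allylic alcohol; silyl ethers and isolated alkenes are inert.

Step 12
Reactants: 17 {(4S)-4-[(tert-butyldimethylsilyl)oxy]-2-[(3E,7E)-9-[(tert-butyldimethylsilyl)oxy]-3,7-dimethylnona-3,7-dien-1-yl]-3,3-dimethylcyclohex-1-en-1-yl}methanol
Product: 20 tert-butyl{[(1S,3R)-3-[(3E,7E)-9-[(tert-butyldimethylsilyl)oxy]-3,7-dimethylnona-3,7-dien-1-yl]-2,2-dimethyl-4-methylidenecyclohexyl]oxy}dimethylsilane, via sulfonylhydrazine 18 (not isolated), via allylic diazene 19 (not isolated)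
Conditions: 2-nitrobenzenesulfonylhydrazide, PPh3, DEAD, THF, −30 °C; then 25 °C
Reagents that add atoms: none
Why: Reductive 1,3-transposition through an allylic diazene, in which Mitsunobu displacement of the primary allylic alcohol, loss of sulfinic acid on warming and retro-ene extrusion of N2 move the double bond into the exocyclic position and deliver hydrogen to the ring carbon from the face opposite the pseudo-axial methyl of the CMe2 group and opposite the silyloxy group, so the (R)-methine centre is set with the side chain cis to the oxygen.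

Step 13
Reactants: 20 tert-butyl{[(1S,3R)-3-[(3E,7E)-9-[(tert-butyldimethylsilyl)oxy]-3,7-dimethylnona-3,7-dien-1-yl]-2,2-dimethyl-4-methylidenecyclohexyl]oxy}dimethylsilane
Product: 21 (2E,6E)-9-[(1R,3S)-3-hydroxy-2,2-dimethyl-6-methylidenecyclohexyl]-3,7-dimethylnona-2,6-dien-1-ol
Conditions: TBAF (3 equiv), THF, 50 °C
Reagents that add atoms: none
Why: Fluoride-mediated cleavage of both silyl ethers, the hindered secondary one requiring warming; no stereocentre or alkene is touched.

Step 14
Reactants: 21 (2E,6E)-9-[(1R,3S)-3-hydroxy-2,2-dimethyl-6-methylidenecyclohexyl]-3,7-dimethylnona-2,6-dien-1-ol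
Product: 22 (2E,6E)-9-[(1R,3S)-3-hydroxy-2,2-dimethyl-6-methylidenecyclohexyl]-3,7-dimethylnona-2,6-dien-1-yl methyl carbonate
Conditions: ClCO2Me (1.1 equiv), pyridine, CH2Cl2, 0 °C
Reagents that add atoms: methyl chloroformate, COC(=O)Cl
Why: Chemoselective acylation of the unhindered primary allylic alcohol in the presence of the secondary alcohol that is flanked by the quaternary carbon.

Step 15
Reactants: 22 (2E,6E)-9-[(1R,3S)-3-hydroxy-2,2-dimethyl-6-methylidenecyclohexyl]-3,7-dimethylnona-2,6-dien-1-yl methyl carbonate; 23 4-hydroxy-6-methyl-2H-pyran-2-one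
Product: 24 sartorypyrone D
Conditions: Pd(PPh3)4 (5 mol %), 23 in excess, THF, 40 °C
Reagents that add atoms: none
Why: Tsuji–Trost C-allylation, in which zerovalent palladium ionises the carbonate with loss of CO2, the released methoxide deprotonates the acidic hydroxypyranone and its C3 attacks the unhindered terminus of the syn π-allyl complex to give the linear (E)-product, any O-allyl product re-ionising under the conditions.

**Compound list**

1 | methyl 4-methyl-3-oxopentanoate | COC(=O)CC(=O)C(C)C | starting material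
2 | acrolein | C=CC=O | starting material
3 | methyl 2-(2-methylpropanoyl)-5-oxopentanoate (Michael adduct) | COC(=O)C(CCC=O)C(=O)C(C)C | intermediate
4 | methyl 4-hydroxy-3,3-dimethyl-2-oxocyclohexane-1-carboxylate (racemic) | COC(=O)C1CCC(O)C(C)(C)C1=O | intermediate
5 | methyl 3,3-dimethyl-2,4-dioxocyclohexane-1-carboxylate | COC(=O)C1CCC(=O)C(C)(C)C1=O | intermediate
6 | sodium 2-(methoxycarbonyl)-6,6-dimethyl-5-oxocyclohex-1-en-1-olate | [Na+].COC(=O)C1=C([O-])C(C)(C)C(=O)CC1 | intermediate
7 | methyl 3,3-dimethyl-4-oxo-2-(trifluoromethanesulfonyloxy)cyclohex-1-ene-1-carboxylate | COC(=O)C1=C(OS(=O)(=O)C(F)(F)F)C(C)(C)C(=O)CC1 | intermediate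
8 | methyl (4S)-4-hydroxy-3,3-dimethyl-2-(trifluoromethanesulfonyloxy)cyclohex-1-ene-1-carboxylate | COC(=O)C1=C(OS(=O)(=O)C(F)(F)F)C(C)(C)[C@@H](O)CC1 | intermediate
9 | methyl (4S)-4-[(tert-butyldimethylsilyl)oxy]-3,3-dimethyl-2-(trifluoromethanesulfonyloxy)cyclohex-1-ene-1-carboxylate | COC(=O)C1=C(OS(=O)(=O)C(F)(F)F)C(C)(C)[C@@H](O[Si](C)(C)C(C)(C)C)CC1 | intermediate
10 | geraniol, (2E)-3,7-dimethylocta-2,6-dien-1-ol | CC(C)=CCC/C(C)=C/CO | starting material
11 | tert-butyl{[(2E)-3,7-dimethylocta-2,6-dien-1-yl]oxy}dimethylsilane | CC(C)=CCC/C(C)=C/CO[Si](C)(C)C(C)(C)C | intermediate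
12 | (2E,6E)-8-[(tert-butyldimethylsilyl)oxy]-2,6-dimethylocta-2,6-dien-1-ol | OC/C(C)=C/CC/C(C)=C/CO[Si](C)(C)C(C)(C)C | intermediate
13 | (2E,6E)-8-[(tert-butyldimethylsilyl)oxy]-2,6-dimethylocta-2,6-dienal | O=C/C(C)=C/CC/C(C)=C/CO[Si](C)(C)C(C)(C)C | intermediate
14 | tert-butyl{[(2E,6E)-3,7-dimethylnona-2,6,8-trien-1-yl]oxy}dimethylsilane | C=C/C(C)=C/CC/C(C)=C/CO[Si](C)(C)C(C)(C)C | intermediate
15 | 9-[(3E,7E)-9-[(tert-butyldimethylsilyl)oxy]-3,7-dimethylnona-3,7-dien-1-yl]-9-borabicyclo[3.3.1]nonane | B1(CC/C(C)=C/CC/C(C)=C/CO[Si](C)(C)C(C)(C)C)C2CCCC1CCC2 | intermediate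
16 | methyl (4S)-4-[(tert-butyldimethylsilyl)oxy]-2-[(3E,7E)-9-[(tert-butyldimethylsilyl)oxy]-3,7-dimethylnona-3,7-dien-1-yl]-3,3-dimethylcyclohex-1-ene-1-carboxylate | COC(=O)C1=C(CC/C(C)=C/CC/C(C)=C/CO[Si](C)(C)C(C)(C)C)C(C)(C)[C@@H](O[Si](C)(C)C(C)(C)C)CC1 | intermediate
17 | {(4S)-4-[(tert-butyldimethylsilyl)oxy]-2-[(3E,7E)-9-[(tert-butyldimethylsilyl)oxy]-3,7-dimethylnona-3,7-dien-1-yl]-3,3-dimethylcyclohex-1-en-1-yl}methanol | OCC1=C(CC/C(C)=C/CC/C(C)=C/CO[Si](C)(C)C(C)(C)C)C(C)(C)[C@@H](O[Si](C)(C)C(C)(C)C)CC1 | intermediate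
18 | N-alkylated 2-nitrobenzenesulfonohydrazide of 17 (the ring CH2 bonded to the sulfonylated nitrogen) | NN(CC1=C(CC/C(C)=C/CC/C(C)=C/CO[Si](C)(C)C(C)(C)C)C(C)(C)[C@@H](O[Si](C)(C)C(C)(C)C)CC1)S(=O)(=O)c1ccccc1[N+](=O)[O-] | intermediate
19 | allylic monoalkyl diazene (ring CH2–N=NH) | N=NCC1=C(CC/C(C)=C/CC/C(C)=C/CO[Si](C)(C)C(C)(C)C)C(C)(C)[C@@H](O[Si](C)(C)C(C)(C)C)CC1 | intermediate
20 | tert-butyl{[(1S,3R)-3-[(3E,7E)-9-[(tert-butyldimethylsilyl)oxy]-3,7-dimethylnona-3,7-dien-1-yl]-2,2-dimethyl-4-methylidenecyclohexyl]oxy}dimethylsilane | C=C1CC[C@H](O[Si](C)(C)C(C)(C)C)C(C)(C)[C@@H]1CC/C(C)=C/CC/C(C)=C/CO[Si](C)(C)C(C)(C)C | intermediate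
21 | (2E,6E)-9-[(1R,3S)-3-hydroxy-2,2-dimethyl-6-methylidenecyclohexyl]-3,7-dimethylnona-2,6-dien-1-ol | C=C1CC[C@H](O)C(C)(C)[C@@H]1CC/C(C)=C/CC/C(C)=C/CO | intermediate
22 | (2E,6E)-9-[(1R,3S)-3-hydroxy-2,2-dimethyl-6-methylidenecyclohexyl]-3,7-dimethylnona-2,6-dien-1-yl methyl carbonate | C=C1CC[C@H](O)C(C)(C)[C@@H]1CC/C(C)=C/CC/C(C)=C/COC(=O)OC | intermediate
23 | 4-hydroxy-6-methyl-2H-pyran-2-one | Cc1cc(O)cc(=O)o1 | starting material
24 | sartorypyrone D, 4-hydroxy-3-[(2E,6E)-9-[(1R,3S)-3-hydroxy-2,2-dimethyl-6-methylidenecyclohexyl]-3,7-dimethylnona-2,6-dien-1-yl]-6-methyl-2H-pyran-2-one | C=C1CC[C@H](O)C(C)(C)[C@@H]1CC/C(C)=C/CC/C(C)=C/Cc1c(O)cc(C)oc1=O | target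

**Step count**

Total: 15 steps. Longest linear sequence: 11 steps (steps 1–5 and 10–15); steps 6–9 prepare the chain in parallel.

**Steps most likely to fail**

Step 1. What may go wrong: a second conjugate addition at the still acidic α-carbon, oligomerisation of acrolein or of the intermediate aldehyde by intermolecular aldol reaction, and slow closure by the hindered isopropyl-side enolate. The fallback sets out from 1 and comes back at 4. Alkylation of 1 with 2-(2-bromoethyl)-1,3-dioxolane (K2CO3, NaI, DMF, 60 °C) should give methyl 2-[2-(1,3-dioxolan-2-yl)ethyl]-4-methyl-3-oxopentanoate F1. Aqueous HCl in THF would then unmask the aldehyde (compound 3) and close the ring by acid-catalysed aldol addition through the more substituted enol. This replaces the conjugate addition to free acrolein by an enolate alkylation with a masked aldehyde and separates the two bond formations.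

Step 12. What may go wrong: poor facial selectivity in the hydrogen transfer to the ring carbon, because the two half-chair conformers deliver hydrogen to opposite faces, or elimination of the Mitsunobu intermediate to a diene. The fallback sets out from 17 and comes back at 20. Acylation with methyl chloroformate and pyridine should give methyl {(4S)-4-[(tert-butyldimethylsilyl)oxy]-2-[(3E,7E)-9-[(tert-butyldimethylsilyl)oxy]-3,7-dimethylnona-3,7-dien-1-yl]-3,3-dimethylcyclohex-1-en-1-yl}methyl carbonate F2. Palladium-catalysed formate hydrogenolysis (Pd(OAc)2, PBu3, ammonium formate, THF, 50 °C) would then pass a hydride from the metal to the more substituted allyl terminus on the metal-bearing face, the metal sitting opposite the pseudo-axial methyl. This is a π-allyl pathway instead of a sigmatropic one and should give the exocyclic alkene with the same sense of induction.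

Step 10. What may go wrong: slow transmetalation and reductive elimination at the triflate flanked by the quaternary carbon, with competing protodeboronation, β-hydride elimination or hydrolysis of the triflate. The fallback sets out from 14 (through borane 15) and 9 and comes back at 16. Oxidative work-up of 15 (NaOH, H2O2) should give (3E,7E)-9-[(tert-butyldimethylsilyl)oxy]-3,7-dimethylnona-3,7-dien-1-ol F3. An Appel reaction (CBr4, PPh3) would give tert-butyl{[(2E,6E)-9-bromo-3,7-dimethylnona-2,6-dien-1-yl]oxy}dimethylsilane F4, and magnesium in THF the Grignard reagent [(3E,7E)-9-[(tert-butyldimethylsilyl)oxy]-3,7-dimethylnona-3,7-dien-1-yl]magnesium bromide F5. Iron-catalysed Kumada-type coupling of F5 with 9 (Fe(acac)3, 5 mol %, THF/NMP, −30 °C) replaces the palladium/boron manifold by a fast low-temperature alkyl Grignard coupling that is well suited to enol triflates of β-keto esters.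

Further compounds
F1 | step 1 | methyl 2-[2-(1,3-dioxolan-2-yl)ethyl]-4-methyl-3-oxopentanoate | COC(=O)C(CCC1OCCO1)C(=O)C(C)C
F2 | step 12 | methyl {(4S)-4-[(tert-butyldimethylsilyl)oxy]-2-[(3E,7E)-9-[(tert-butyldimethylsilyl)oxy]-3,7-dimethylnona-3,7-dien-1-yl]-3,3-dimethylcyclohex-1-en-1-yl}methyl carbonate | COC(=O)OCC1=C(CC/C(C)=C/CC/C(C)=C/CO[Si](C)(C)C(C)(C)C)C(C)(C)[C@@H](O[Si](C)(C)C(C)(C)C)CC1
F3 | step 10 | (3E,7E)-9-[(tert-butyldimethylsilyl)oxy]-3,7-dimethylnona-3,7-dien-1-ol | OCC/C(C)=C/CC/C(C)=C/CO[Si](C)(C)C(C)(C)C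
F4 | step 10 | tert-butyl{[(2E,6E)-9-bromo-3,7-dimethylnona-2,6-dien-1-yl]oxy}dimethylsilane | BrCC/C(C)=C/CC/C(C)=C/CO[Si](C)(C)C(C)(C)C
F5 | step 10 | [(3E,7E)-9-[(tert-butyldimethylsilyl)oxy]-3,7-dimethylnona-3,7-dien-1-yl]magnesium bromide | Br[Mg]CC/C(C)=C/CC/C(C)=C/CO[Si](C)(C)C(C)(C)C
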